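Locants: chromone O1–C8a unprimed; dihydropyranone O1'–C6' (C2' bears CH3, C4' is the carbonyl, C6' bears the side chain); "methine" is the stereogenic CH(CH3) between C6' and the benzylic CH2.
Cuts, in retrosynthetic order: O1'–C6' with the C5'=C6' unsaturation (cyclodehydration) to an open-chain silyloxy 1,3-diketone; C5'–C6' (Claisen condensation) to a chiral methyl ketone and an aryl lactone; lactone C–O and chromone C6–CH2 (Negishi coupling) to 6-iodoeugenin and a chiral bromo ester; C6–I and O7–CH3 back to noreugenin.
Enabling features: C2', C4' and C6' are all oxygenated (O1' bridges C2' and C6'), so the ring is a cyclised, dehydrated δ-hydroxy-β-diketone (a triketide unit) and can be closed last as in polyketide biosynthesis; the 5-OH lies ortho to the C6 side chain, four atoms from its acyl carbon, so it can hold that carbon as a six-membered aryl lactone that activates it for the C5'–C6' bond and is opened again in that event.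
Forward: the two chromone rings are bought with noreugenin; O7 is methylated and C6 iodinated; the four-carbon acid chain is joined at C6; a temporary lactone ring is closed and then opened by an enolate, which completes the chain; the dihydropyranone ring closes last.
Stereochemistry: both centres are bought and never sit at a reacting carbon: the R methine from methyl (2S)-3-bromo-2-methylpropanoate (same spatial arrangement, descriptor changed by priority only), S at C2' from (2S)-pent-4-en-2-ol.

Key step: step 8

Remark: 1, 4 and 8 are taken as commercial compounds, 4 and 8 as single enantiomers.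

Step 1
Reactants: 1 noreugenin (5,7-dihydroxy-2-methyl-4H-chromen-4-one)
Product: 2 eugenin (5-hydroxy-7-methoxy-2-methyl-4H-chromen-4-one)
Conditions: MeI (1.1 equiv), K2CO3, acetone, reflux
Reagents that add atoms: iodomethane, CI
Why: Williamson ether synthesis: the 5-OH is held in a hydrogen bond to the C4 carbonyl and is far less acidic and nucleophilic than the 7-OH, so one equivalent of MeI under K2CO3 should methylate O7 only.

Step 2
Reactants: 2 eugenin
Product: 3 5-hydroxy-6-iodo-7-methoxy-2-methyl-4H-chromen-4-one
Conditions: BnNMe3·ICl2 (1.1 equiv), CaCO3, CH2Cl2/MeOH, rt, dark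
Reagents that add atoms: benzyltrimethylammonium dichloroiodate, C[N+](C)(C)Cc1ccccc1.Cl[I-]Cl
Why: Electrophilic aromatic iodination: with O7 alkylated and O5 free, the dichloroiodate should deliver iodine ortho to the free phenol at C6 (the position flanked by both oxygen substituents) in preference to C8 and C3, the selectivity known for 5-hydroxy-7-alkoxy chromones and flavones, while CaCO3 takes up the HCl.

Step 3
Reactants: 3 5-hydroxy-6-iodo-7-methoxy-2-methyl-4H-chromen-4-one; 4 methyl (2S)-3-bromo-2-methylpropanoate
Product: 6 methyl (2R)-3-(5-hydroxy-7-methoxy-2-methyl-4-oxo-4H-chromen-6-yl)-2-methylpropanoate, via zinc homoenolate 5 (not isolated)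
Conditions: 4 (3 equiv), Zn dust, LiCl, THF, 40 °C; then 3, Pd(OAc)2 (5 mol %), SPhos (10 mol %), THF/DMA, 50 °C
Reagents that add atoms: none
Why: Negishi cross-coupling: zinc inserts into the primary C–Br bond to give a chelated β-zincio ester whose stereocentre is not the metallated carbon, and Pd(OAc)2/SPhos couples primary alkylzinc halides with doubly ortho-substituted aryl iodides faster than β-hydride elimination, the excess of 5 covering any loss to the acidic 5-OH, so the (S)-bromide should give the (R)-ester with unchanged spatial arrangement.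

Step 4
Reactants: 6 methyl (2R)-3-(5-hydroxy-7-methoxy-2-methyl-4-oxo-4H-chromen-6-yl)-2-methylpropanoate
Product: 7 (3R)-5-methoxy-3,8-dimethyl-3,4-dihydro-2H,10H-pyrano[2,3-f]chromene-2,10-dione (six-membered aryl lactone between O5 and the side-chain carboxyl)
Conditions: TsOH·H2O (10 mol %), toluene, reflux, 4 Å MS (removal of MeOH)
Reagents that add atoms: none
Why: Acid-catalysed intramolecular transesterification (lactonisation): O5 and the ester carbon are placed for a six-membered ring and removal of methanol drives the equilibrium, which masks the phenol and turns the unreactive methyl ester into an activated aryl ester without touching the stereocentre, any lactone already formed in step 3 converging here.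

Step 5
Reactants: 8 (2S)-pent-4-en-2-ol
Product: 9 tert-butyl(dimethyl){[(2S)-pent-4-en-2-yl]oxy}silane
Conditions: TBSCl, imidazole, CH2Cl2, 0 °C to rt
Reagents that add atoms: tert-butyldimethylsilyl chloride, CC(C)(C)[Si](C)(C)Cl
Why: Silyl ether formation: the secondary alcohol is silylated without any bond to the stereocentre being broken, which blocks retro-aldol and alkoxide chemistry in the later enolate step.

Step 6
Reactants: 9 tert-butyl(dimethyl){[(2S)-pent-4-en-2-yl]oxy}silane
Product: 10 (4S)-4-{[tert-butyl(dimethyl)silyl]oxy}pentan-2-one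
Conditions: PdCl2 (10 mol %), CuCl (1 equiv), O2 (1 atm), DMF/H2O (7:1), rt
Reagents that add atoms: water, O
Why: Tsuji–Wacker oxidation: Markovnikov hydroxypalladation of the terminal alkene and β-hydride elimination should give the methyl ketone, with O2 as terminal oxidant through the CuCl couple (net equation alkene plus half an equivalent of O2, no co-product) and the silyl ether and stereocentre untouched.

Step 7
Reactants: 10 (4S)-4-{[tert-butyl(dimethyl)silyl]oxy}pentan-2-one; 7 (3R)-5-methoxy-3,8-dimethyl-3,4-dihydro-2H,10H-pyrano[2,3-f]chromene-2,10-dione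
Product: 12 6-[(2R,7S)-7-{[tert-butyl(dimethyl)silyl]oxy}-2-methyl-3,5-dioxooctyl]-5-hydroxy-7-methoxy-2-methyl-4H-chromen-4-one, via lithium enolate 11 (not isolated)
Conditions: 10 (2.5 equiv), LiN(i-Pr)2 (2.4 equiv), THF, −78 °C; then 7, −78 °C; AcOH quench
Reagents that add atoms: none
Why: Crossed Claisen condensation: the kinetic lithium enolate at the methyl group of 10 attacks the aryl ester carbonyl of 7 and expels the phenoxide, which opens the temporary lactone ring and frees the 5-OH, and the β-diketone is at once deprotonated by the second equivalent of enolate so that no second addition can follow, while at −78 °C acyl transfer should outrun proton abstraction from the methine and both stereocentres stay as they are.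

Step 8
Reactants: 12 6-[(2R,7S)-7-{[tert-butyl(dimethyl)silyl]oxy}-2-methyl-3,5-dioxooctyl]-5-hydroxy-7-methoxy-2-methyl-4H-chromen-4-one
Product: 15 5-hydroxy-7-methoxy-2-methyl-6-{(2R)-2-[(2S)-2-methyl-4-oxo-3,4-dihydro-2H-pyran-6-yl]propyl}-4H-chromen-4-one (CNP0231471.1), via hydroxy diketone 13 (not isolated), via cyclic hemiketal 14 (not isolated)
Conditions: HF (48 % aq.), MeCN, 0 °C to rt; then TsOH·H2O (cat.), CH2Cl2, 4 Å MS, rt
Reagents that add atoms: none
Why: Aqueous HF removes the silyl group to give the free δ-hydroxy-β-diketone 13, whose hydroxyl adds to the distal ketone (the one next to the methine) in a 6-exo-trig closure to the hemiketal 14; acid-catalysed loss of water from this β-hydroxy ketone through the oxocarbenium ion then gives the vinylogous ester, whose conjugation is the driving force. The closest known reaction type is the biomimetic cyclodehydration of δ-hydroxy-β-diketones (triketide units) to 2,3-dihydro-4H-pyran-4-ones. No new stereocentre arises: C2' stays S because its oxygen acts as the nucleophile and the C2'–O bond is never broken, and the methine stays R because the 1,3-diketone enolises toward the central CH2 and not toward the methine. Regioselectivity is fixed by ring size, since attack on the nearer ketone would give an oxetane. The step needs chemoselectivity for the aliphatic hydroxyl over the 5-OH, which is secured by the strong hydrogen bond of the 5-OH to the chromone C4 carbonyl and by reversibility, as a hemiketal of the phenol cannot reach the alkoxy-stabilised vinylogous ester and returns to 13. Mild acid at or below room temperature is chosen to avoid elimination of the C2' oxygen, which would erase that stereocentre.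

Compound list
1 | noreugenin, 5,7-dihydroxy-2-methyl-4H-chromen-4-one | Cc1cc(=O)c2c(O)cc(O)cc2o1 | starting material
2 | eugenin, 5-hydroxy-7-methoxy-2-methyl-4H-chromen-4-one | COc1cc2oc(C)cc(=O)c2c(O)c1 | intermediate
3 | 5-hydroxy-6-iodo-7-methoxy-2-methyl-4H-chromen-4-one | COc1cc2oc(C)cc(=O)c2c(O)c1I | intermediate
4 | methyl (2S)-3-bromo-2-methylpropanoate | BrC[C@@H](C)C(=O)OC | starting material
5 | [(2S)-3-methoxy-2-methyl-3-oxopropyl]zinc bromide | Br[Zn]C[C@@H](C)C(=O)OC | intermediate (not isolated)
6 | methyl (2R)-3-(5-hydroxy-7-methoxy-2-methyl-4-oxo-4H-chromen-6-yl)-2-methylpropanoate | COc1cc2oc(C)cc(=O)c2c(O)c1C[C@@H](C)C(=O)OC | intermediate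
7 | (3R)-5-methoxy-3,8-dimethyl-3,4-dihydro-2H,10H-pyrano[2,3-f]chromene-2,10-dione | COc1cc2oc(C)cc(=O)c2c3c1C[C@@H](C)C(=O)O3 | intermediate
8 | (2S)-pent-4-en-2-ol | C=CC[C@H](C)O | starting material
9 | tert-butyl(dimethyl){[(2S)-pent-4-en-2-yl]oxy}silane | C=CC[C@H](C)O[Si](C)(C)C(C)(C)C | intermediate
10 | (4S)-4-{[tert-butyl(dimethyl)silyl]oxy}pentan-2-one | CC(=O)C[C@H](C)O[Si](C)(C)C(C)(C)C | intermediate
11 | lithium (4S)-4-{[tert-butyl(dimethyl)silyl]oxy}pent-1-en-2-olate | [Li]OC(=C)C[C@H](C)O[Si](C)(C)C(C)(C)C | intermediate (not isolated)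
12 | 6-[(2R,7S)-7-{[tert-butyl(dimethyl)silyl]oxy}-2-methyl-3,5-dioxooctyl]-5-hydroxy-7-methoxy-2-methyl-4H-chromen-4-one | COc1cc2oc(C)cc(=O)c2c(O)c1C[C@@H](C)C(=O)CC(=O)C[C@H](C)O[Si](C)(C)C(C)(C)C | intermediate
13 | 5-hydroxy-6-[(2R,7S)-7-hydroxy-2-methyl-3,5-dioxooctyl]-7-methoxy-2-methyl-4H-chromen-4-one | COc1cc2oc(C)cc(=O)c2c(O)c1C[C@@H](C)C(=O)CC(=O)C[C@H](C)O | intermediate (not isolated)
14 | 5-hydroxy-6-{(2R)-2-[(6S)-2-hydroxy-6-methyl-4-oxooxan-2-yl]propyl}-7-methoxy-2-methyl-4H-chromen-4-one (both configurations at the hemiketal carbon) | COc1cc2oc(C)cc(=O)c2c(O)c1C[C@@H](C)C1(O)CC(=O)C[C@H](C)O1 | intermediate (not isolated)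
15 | 5-hydroxy-7-methoxy-2-methyl-6-{(2R)-2-[(2S)-2-methyl-4-oxo-3,4-dihydro-2H-pyran-6-yl]propyl}-4H-chromen-4-one | COc1cc2oc(C)cc(=O)c2c(O)c1C[C@@H](C)C1=CC(=O)C[C@H](C)O1 | target

Total step count: 8. Longest linear sequence: 6 steps (steps 1, 2, 3, 4, 7 and 8 from 1); the branch from 8 (steps 5 and 6) joins at step 7.

Steps most likely to fail

Step 3 (Negishi coupling). What may go wrong: slow oxidative addition and transmetalation at the doubly ortho-substituted iodide that carries a zinc phenoxide, with protodeiodination of 3 or β-hydride elimination from the alkylpalladium species, and protonolysis of 5 by the phenol. Fallback (sets out from 3, returns at 6): the stereocentre is made by catalysis instead of being bought. A Mizoroki–Heck reaction of 3 with methyl methacrylate (C=C(C)C(=O)OC; Pd(OAc)2, P(o-tol)3, Et3N, DMF, 100 °C) should give the (E)-2-methylcinnamate F1. Asymmetric hydrogenation of its trisubstituted double bond with [Ir(cod)(L)]BArF (L = chiral phosphinooxazoline, the enantiomer being chosen for the R product; H2, CH2Cl2, rt) should then lead to 6.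

Step 7 (Claisen condensation). What may go wrong: proton abstraction from the methine next to the aryl ester carbonyl by the enolate (epimerisation, in the extreme loss of phenoxide to a ketene), proton exchange with the acidic 2-methyl group of the chromone, or equilibration of the enolate toward C3 with loss of silanolate. Fallback (sets out from 7, returns at 12): the nucleophile is changed to a weakly basic acetylide and the acyl donor to a Weinreb amide, the ynone serving as a latent 1,3-diketone. Lactone 7 is opened with MeNH(OMe)·HCl/AlMe3 (CH2Cl2, 0 °C to rt) to the Weinreb amide F2. Commercial (2S)-pent-4-yn-2-ol (C#CC[C@H](C)O) is silylated (TBSCl, imidazole) to the silyl ether F3, whose lithium acetylide (n-BuLi, THF, −78 °C, 3 equiv, the first equivalent being taken up by the phenol) adds to F2 to give the ynone F4. Conjugate addition of Et2NH (EtOH, rt) gives the enaminone F5, and mild hydrolysis (aqueous oxalic acid, THF) gives 12.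

Step 8 (key cyclodehydration). What may go wrong: under protic acid the diketone may enolise toward the methine (loss of configuration next to C6'), the C2' oxygen may be lost by elimination before the ring closes (a crotonyl diketone that would re-close without stereocontrol), or the dehydration may stall at the hemiketal. Fallback (sets out from 7 and 9, returns at 15): the ring is closed by neutral gold catalysis on a β-hydroxy ynone, in which no 1,3-diketone is ever present. Lactone 7 is reduced with i-Bu2AlH (CH2Cl2, −78 °C) to the lactol F6, which through its open hydroxy aldehyde form is homologated with the Ohira–Bestmann reagent (dimethyl (1-diazo-2-oxopropyl)phosphonate, K2CO3, MeOH) to the terminal alkyne F7. Ozonolysis of 9 (O3, CH2Cl2, −78 °C; then PPh3) gives the aldehyde F8. Its slow addition to the zinc acetylide of F7 (Zn(OTf)2, Et3N, toluene, rt) gives the propargylic alcohol F9 as a mixture of carbinol epimers, MnO2 (CH2Cl2) oxidises it to the ynone F10, and HF·pyridine (THF) frees the β-hydroxy ynone F11. Ph3PAuCl/AgOTf (5 mol %, CH2Cl2, rt) should then effect 6-endo-dig addition of the secondary hydroxyl to the alkyne carbon next to the methine and give 15 directly.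

Further compounds
F1 | step 3 | methyl (2E)-3-(5-hydroxy-7-methoxy-2-methyl-4-oxo-4H-chromen-6-yl)-2-methylprop-2-enoate | COc1cc2oc(C)cc(=O)c2c(O)c1/C=C(\C)C(=O)OC
F2 | step 7 | (2R)-3-(5-hydroxy-7-methoxy-2-methyl-4-oxo-4H-chromen-6-yl)-N-methoxy-N,2-dimethylpropanamide | COc1cc2oc(C)cc(=O)c2c(O)c1C[C@@H](C)C(=O)N(C)OC
F3 | step 7 | tert-butyl(dimethyl){[(2S)-pent-4-yn-2-yl]oxy}silane | C#CC[C@H](C)O[Si](C)(C)C(C)(C)C
F4 | step 7 | 6-[(2R,7S)-7-{[tert-butyl(dimethyl)silyl]oxy}-2-methyl-3-oxooct-4-yn-1-yl]-5-hydroxy-7-methoxy-2-methyl-4H-chromen-4-one | COc1cc2oc(C)cc(=O)c2c(O)c1C[C@@H](C)C(=O)C#CC[C@H](C)O[Si](C)(C)C(C)(C)C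
F5 | step 7 | 6-[(2R,7S)-7-{[tert-butyl(dimethyl)silyl]oxy}-5-(diethylamino)-2-methyl-3-oxooct-4-en-1-yl]-5-hydroxy-7-methoxy-2-methyl-4H-chromen-4-one | COc1cc2oc(C)cc(=O)c2c(O)c1C[C@@H](C)C(=O)C=C(N(CC)CC)C[C@H](C)O[Si](C)(C)C(C)(C)C
F6 | step 8 | (3R)-2-hydroxy-5-methoxy-3,8-dimethyl-3,4-dihydro-2H,10H-pyrano[2,3-f]chromen-10-one | COc1cc2oc(C)cc(=O)c2c3c1C[C@@H](C)C(O)O3
F7 | step 8 | 5-hydroxy-7-methoxy-2-methyl-6-[(2R)-2-methylbut-3-yn-1-yl]-4H-chromen-4-one | COc1cc2oc(C)cc(=O)c2c(O)c1C[C@@H](C)C#C
F8 | step 8 | (3S)-3-{[tert-butyl(dimethyl)silyl]oxy}butanal | O=CC[C@H](C)O[Si](C)(C)C(C)(C)C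
F9 | step 8 | 6-[(2R,7S)-7-{[tert-butyl(dimethyl)silyl]oxy}-5-hydroxy-2-methyloct-3-yn-1-yl]-5-hydroxy-7-methoxy-2-methyl-4H-chromen-4-one | COc1cc2oc(C)cc(=O)c2c(O)c1C[C@@H](C)C#CC(O)C[C@H](C)O[Si](C)(C)C(C)(C)C
F10 | step 8 | 6-[(2R,7S)-7-{[tert-butyl(dimethyl)silyl]oxy}-2-methyl-5-oxooct-3-yn-1-yl]-5-hydroxy-7-methoxy-2-methyl-4H-chromen-4-one | COc1cc2oc(C)cc(=O)c2c(O)c1C[C@@H](C)C#CC(=O)C[C@H](C)O[Si](C)(C)C(C)(C)C
F11 | step 8 | 5-hydroxy-6-[(2R,7S)-7-hydroxy-2-methyl-5-oxooct-3-yn-1-yl]-7-methoxy-2-methyl-4H-chromen-4-one | COc1cc2oc(C)cc(=O)c2c(O)c1C[C@@H](C)C#CC(=O)C[C@H](C)O
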